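The constants read here from the eta and theta runs are not rates but ratios of amounts.

| flask | electrophile | nucleophile | protic impurity | remark | time |
|---|---|---|---|---|---|
| eta | 0.10 M | 0.105 M | 0.015 M | run made earlier |  |
| theta | 0.20 M | 0.105 M | 0.010 M | run made earlier |  |
| Thursday's | 0.10 M | 0.420 M | 0.0100 M |  | 25 min |
| Tuesday's | 0.10 M | 0.210 M | 0.0100 M |  | 25 min |
| Monday's | 0.10 M | 0.100 M | 0.0100 M |  | 25 min |

| run | time / min | electrophile / % | target / % |
|---|---|---|---|
| eta | 1.33 | 64.2 | 21.8 |
| eta | 2.50 | 56.5 | 29.5 |
| eta | 4.00 | 51.4 | 36.6 |
| eta | 8.00 | 40.7 | 44.3 |
| eta | 15.0 | 35.5 | 49.8 |
| theta | 1.33 | 75.6 | 16.5 |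
| theta | 4.00 | 72.1 | 23.1 |
| theta | 8.00 | 68.5 | 27.7 |
| theta | 10.0 | 66.5 | 28.1 |
| theta | 15.0 | 65.4 | 27.6 |

(standard deviation of a reading: 1 percentage point)

- the earlier runs were read with a standard deviation of 1 percentage point

- part of the electrophile that has reacted at the end, Thursday's
- part of the electrophile that has reacted at the end, Tuesday's
- part of the electrophile that has reacted at the end, Monday's
- what raising the concentration of nucleophile from its lowest to its highest value here does to the part of the electrophile that has reacted (changes below 5 percentage points count as none) (it falls / it rises / no change)

By its last reading, the eta run is missing 0.0147 M of electrophile that never appeared as target, against 0.015 M of protic impurity charged, so these readings point to about one electrophile per impurity. In the theta run, the last reading of target stood at 0.0552 M with electrophile still present, half of the nucleophile charged, so these readings point to about two nucleophile per target. For Monday's flask, the nucleophile divided by two, plus the impurity, over the electrophile gives 60.0%. This ratio is the stall level S, the part of the electrophile reacted if each target takes two nucleophile and each impurity takes one electrophile. It stands below the full charge, so my reckoning takes nucleophile as the limiting reagent in Monday's flask.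

From above, one nucleophile per target would give 110%, more than the charge, so the first bound is merely 100%. The readings tighten it. At its last reading the theta run stood at 1.11 times its own S, and the eta run at 0.956 times its own. My bracket for Monday's is therefore 57.3% to 66.4%. Tuesday's S is 115% and Thursday's is 220%. Both lie above the charge, so their ceiling is 100%.

The forecast, reasoning from “two nucleophile per target”, gives 60% for Monday's, with a range of 56% to 65%, then 97% for Tuesday's and 100% for Thursday's, and its verdict on the part reacted, as nucleophile goes from lowest to highest, is “it rises”. Its Monday value lies inside the bracket.

The flasks give 61.1% on Monday, 96.8% on Tuesday and >99.9% on Thursday, so the verdict on the part reacted, as nucleophile goes from lowest to highest, is “it rises”, by 39 points.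

    electrophile + nucleophile → acid set free + target (k = 0.0700 M⁻¹ s⁻¹)
    nucleophile + acid set free ⇌ protonated nucleophile, settled at all times (K = 25000 M⁻¹)
    2 electrophile → self-condensation product (k = 1.20 × 10⁻⁴ M⁻¹ s⁻¹)
    electrophile + protic impurity → quenched substrate (k = 0.330 M⁻¹ s⁻¹)
    nucleophile ⇌ dormant form (K = 1.00, k = 0.0160 s⁻¹)

Monday's 61.1% stands beside its S of 60.0%, although the flask also holds 0.834% of self-condensation product, which S does not count. A neighbouring flask, Monday's with 0.040 M of nucleophile, has an S of 30.0% and gave 33.0%. Monday's flask has not come to rest: at 250 min, against the 25 min asked, it reaches 71.4%, above the bracket, while Tuesday's reaches 100% and Thursday's 100%. Over that stretch, Monday's electrophile falls from 38.9% to 28.6%, its target climbs to 57.1%, and its self-condensation product climbs to 4.28%.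

(All runs were computed with made-up constants; scatter was added.)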